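## The problem

Numbering used here: ring A is the benzene ring, with C1 (OMe), C2 (side chain) and C4 (acrylic acid). The side chain runs C1' (benzylic) to C8', with the methyl on C3', the acetoxy group on C4' and the dimethyl terminus at C7'. The acrylate carbons are Cα (next to CO2H) and Cβ (on the ring).

- No ring has to be made: ring A is a 1,2,4-trisubstituted anisole, and the work lies in attaching two chains to it at the right positions with the right alkene geometries (Z at Cα=Cβ, E at C2'=C3').
- The only stereocentre is C4' (R). Nothing else in the molecule can relay chirality to it, so a chiral reagent or catalyst must set it.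
- C4' is allylic and esterified, so it ionises easily; it must be created late and never meet strong acid or zerovalent palladium afterwards.
- The C5'–C7' prenyl unit must be attached in the linear sense, whereas prenyl-metal reagents add to aldehydes through their dimethyl-substituted carbon.
- The Z-acrylic acid is the less stable geometric isomer and isomerises under acid, heat, light or reversible conjugate addition.
- The acetate cannot coexist with hydroxide, which dictates the order of ester cleavage and acetylation.
- The feature that opens the key step is that the acrylate sits at C4, para to the C1 methoxy group and therefore at the most nucleophilic C–H of a 2-alkylanisole. Its Z geometry is exactly what anti addition of that C–H across a propiolate delivers, so the C4–Cβ bond and the Z alkene can be made in one operation.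

## Retrosynthesis

**Acetate, 11 ⇒ 9 (through 10).** The C4'–O acyl bond is cut first because the acetate is the group least tolerant of base and of ionising conditions. Putting it on last, onto the free hydroxy acid 9, avoids any later ester hydrolysis in its presence; the reverse order would demand an orthogonal ester. In the forward sense the alcohol is acetylated while the carboxyl group passes through the mixed anhydride 10, which water must return to the acid.

**Methyl ester, 9 ⇒ 8.** The acid is masked as the methyl ester that the key step delivers directly. It keeps the carboxyl group silent through the organoboron and metathesis steps. The forward reaction is a saponification that must leave the Z alkene and the allylic alcohol alone.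

**Prenyl terminus, 8 ⇒ 7.** The C6'=C7' double bond is cut back to a terminal vinyl group. Cutting C4'–C5' with an intact prenyl group would give the branched isomer in the forward direction; cutting the alkene turns the problem into a plain allyl addition followed by cross-metathesis. Precursor 7 is three carbons smaller. The metathesis must touch only the monosubstituted alkene among four C=C bonds.

**Stereocentre, 7 ⇒ 5 (through 6).** The C4'–C5' bond is cut, leaving the α-methyl enal 5. Cutting C3'–C4' instead would need an alkenyl-metal species and a labile β,γ-unsaturated aldehyde. Precursor 5 is achiral, so the forward step must rely on reagent control for facial selectivity and must choose the aldehyde over the ester; it passes through the borinate 6.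

**Key cut, 5 ⇒ 3 + 4.** The C4–Cβ bond is cut, giving the 2-substituted anisole 3 and methyl propiolate 4. The classical cut at Cα=Cβ would need a prior formylation of the ring and a Z-selective phosphonate olefination; this cut uses the native C4–H bond and gives the Z geometry by mechanism. It is placed before the stereocentre, the prenyl alkene and the acetate exist, because none of them would survive the acidic medium, whereas the conjugated enal of 3 is electron-poor and should.

**Enal, 3 ⇒ 1 + 2.** The C2'=C3' double bond is cut by cross-metathesis to commercial 2-allylanisole 1 and methacrolein 2. A Wittig route would start from an enolisable arylacetaldehyde; the metathesis cut uses two stable alkenes and should give the E enal. The forward reaction must avoid migration of the allyl double bond toward the ring.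

## Roads not taken

**Alternative 1:** Ring A itself is cut at two ring bonds (C1–C6 and C2–C3).
- Forward step: methyl coumalate A2 and the 1-methoxyalkyne A3, which carries the complete silyl-protected side chain, would combine by inverse-electron-demand [4+2] cycloaddition and lose CO2 to give the benzoate A1.
- Merits: the substitution pattern is fixed by construction, with no ortho/para question, and no strong acid is involved.
- Weak points: A3 is an ynol ether with a skipped ene–yne unit, sensitive to acid, to heat and to propargyl–allyl isomerisation. It needs its own asymmetric synthesis, so the most valuable fragment is risked in a thermal ring-forming step.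
- After the key step: A1 is a benzoate, one carbon short of the acrylate and at the wrong oxidation level. Reduction, reoxidation, a Z-selective olefination, desilylation, acetylation and ester cleavage would still follow.
- Comparison: this road is better in positional certainty. The chosen plan sets against it that the correctly substituted ring is bought as 1 and that the Z-acrylate arises in one step, giving six steps in total.

**Alternative 2:** The C5'–C6' bond is cut.
- Forward step: the N-hydroxyphthalimide ester A5 of the (R)-β-acetoxy acid and 1-bromo-2-methylprop-1-ene A6 would be coupled at a cathode with NiCl2(dme) and 2,2'-bipyridine, with loss of CO2, to give the silylethyl ester A4.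
- Merits: the prenyl terminus arrives in the linear sense with no regiochemical question. The 2-(trimethylsilyl)ethyl ester of A4 can be removed with fluoride beside the acetate, a cleaner endgame than the saponify-then-acetylate order of the chosen plan, which has to accept the transient mixed anhydride 10.
- Weak points: the radical formed at C5' is β to the acetoxy group and homoallylic to C2'=C3'. The alkylnickel species can lose acetate by β-elimination, and 3-exo closure and reopening of the homoallyl radical would move the radical to C4' and erase the stereocentre. The Z-acrylate is both a radical acceptor and reducible at the cathode, which invites isomerisation to E.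
- Comparison: A5 must already contain the whole remainder of the molecule, so the sequence is long and linear. The chosen plan has no radical or reductive step once C4' exists.

**Alternative 3:** The C3'–C4' bond is cut.
- Forward step: the (E)-alkenyl iodide A8 and 4-methylpent-3-enal A9 would be joined by CrCl2 with catalytic NiCl2 and a chiral oxazoline–sulfonamide ligand to give the carbinol A7, which is the same compound as 8.
- Merits: this is the most convergent road. Fragment union and stereocentre come in one step, the linear prenyl unit is built into A9, and organochromium reagents choose aldehydes over esters. It would reach 8 in one step where the chosen plan needs steps 3 and 4.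
- Weak points: A8 has iodine on the methyl-bearing carbon of a trisubstituted alkene. It is not available by carbometalation of a terminal alkyne, so it needs a regio- and stereocontrolled route of its own, and the Z-acrylate must still be put on A8. A9 is a volatile β,γ-unsaturated aldehyde that slips into conjugation. Enantioselectivity in this ligand-controlled coupling depends strongly on the substrate pair.
- Comparison: the chosen plan sets against the better convergence a reagent-controlled allylboration of an α-methyl enal, a well-behaved substrate class, and the use of commercial building blocks only.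

Key step: step 2

Assumption: the conjugated enal of 3 and 5 is taken to tolerate CF3CO2H/CH2Cl2 at 0 °C to room temperature for the short time the hydroarylation needs; the fallback for step 2 covers the opposite case.

## Steps

Step 1
Reactants: 1 2-allylanisole; 2 methacrolein
Product: 3 (E)-4-(2-methoxyphenyl)-2-methylbut-2-enal
Conditions: 2 (5 equiv), second-generation Grubbs catalyst RuCl2(=CHPh)(PCy3)(H2IMes) (3 mol %), 1,4-benzoquinone (10 mol %), CH2Cl2, 40 °C
Reagents that add atoms: none
Why: Olefin cross-metathesis of a terminal alkene with a 1,1-disubstituted enal, driven by loss of ethylene; the trisubstituted enal should form as the E isomer (formyl trans to C1') and not re-enter the cycle, and benzoquinone suppresses ruthenium hydride migration of the allyl double bond.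

Step 2
Reactants: 3 (E)-4-(2-methoxyphenyl)-2-methylbut-2-enal; 4 methyl propiolate
Product: 5 methyl (Z)-3-{4-methoxy-3-[(E)-3-methyl-4-oxobut-2-enyl]phenyl}acrylate
Conditions: 4 (1.3 equiv), Pd(OAc)2 (5 mol %), CF3CO2H/CH2Cl2 (1:1), 0 °C → rt
Reagents that add atoms: none
Why: This is a Fujiwara-type trans-hydroarylation of a propiolate by an electron-rich arene, a known reaction class for anisoles. Pd(OAc)2 in CF3CO2H gives a cationic divalent palladium trifluoroacetate that binds the alkyne of 4; ring A of 3 attacks the alkyne β-carbon from the side opposite the metal in a Friedel–Crafts manner, forming the C4–Cβ bond and an alkenylpalladium species. Protonolysis of the alkenyl–palladium bond with retention leaves aryl and ester cis, so the Z geometry follows from anti addition under kinetic control; no ring is closed and no stereocentre is formed. Site selectivity for C4 is secured by the C1 methoxy group: C4 is para to it, C6 is ortho but shielded by the methoxy methyl that the C2 substituent turns toward that side, and C3 and C5 are meta and unactivated. Chemoselectivity against the side chain rests on the C2'=C3' alkene being conjugated to the formyl group, hence neither basic nor nucleophilic, and on the E geometry holding the aldehyde away from ring A. A second alkyne insertion and Z to E isomerisation are limited by the small excess of 4, the low temperature and quenching as soon as 3 is consumed.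

Step 3
Reactants: 5 methyl (Z)-3-{4-methoxy-3-[(E)-3-methyl-4-oxobut-2-enyl]phenyl}acrylate
Product: 7 methyl (Z)-3-{3-[(2E,4R)-4-hydroxy-3-methylhepta-2,6-dienyl]-4-methoxyphenyl}acrylate, via diisopinocampheylborinate ester of the carbinol 6 (not isolated)
Conditions: (+)-Ipc2BOMe [from (−)-α-pinene], allylMgBr, Et2O, 0 °C → rt; then 5, −78 °C; then NaBO3·4H2O, THF/H2O, rt
Reagents that add atoms: B-allyldiisopinocampheylborane, C=CCB([C@H]1C[C@H]2C[C@@H]([C@@H]1C)C2(C)C)[C@H]1C[C@H]2C[C@@H]([C@@H]1C)C2(C)C, made in the flask from allylmagnesium bromide, C=CC[Mg]Br, and (+)-B-methoxydiisopinocampheylborane, COB([C@H]1C[C@H]2C[C@@H]([C@@H]1C)C2(C)C)[C@H]1C[C@H]2C[C@@H]([C@@H]1C)C2(C)C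
Why: Brown asymmetric allylboration through a closed six-membered chair transition state, chemoselective for the aldehyde over the ester and enoate at −78 °C. The isopinocampheyl groups derived from (−)-α-pinene direct the allyl group to the Re face of the enal carbonyl, which sets C4' as R (OH > C3' > C5' > H); perborate then cleaves the borinate 6 under conditions mild enough for the methyl ester.

Step 4
Reactants: 7 methyl (Z)-3-{3-[(2E,4R)-4-hydroxy-3-methylhepta-2,6-dienyl]-4-methoxyphenyl}acrylate
Product: 8 methyl (Z)-3-{3-[(2E,4R)-4-hydroxy-3,7-dimethylocta-2,6-dienyl]-4-methoxyphenyl}acrylate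
Conditions: 2-methyl-2-butene/CH2Cl2 (1:1), second-generation Grubbs catalyst RuCl2(=CHPh)(PCy3)(H2IMes) (5 mol %), 1,4-benzoquinone (10 mol %), rt
Reagents that add atoms: 2-methyl-2-butene, CC=C(C)C
Why: Olefin cross-metathesis with 2-methyl-2-butene in large excess exchanges the terminal methylene for an isopropylidene group with release of propene, giving the linear prenyl unit that direct prenyl-metal addition would not give. The trisubstituted C2'=C3' alkene and the electron-poor β-aryl acrylate should stay outside the catalytic cycle at room temperature, and C4' is not touched.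

Step 5
Reactants: 8 methyl (Z)-3-{3-[(2E,4R)-4-hydroxy-3,7-dimethylocta-2,6-dienyl]-4-methoxyphenyl}acrylate
Product: 9 (Z)-3-{3-[(2E,4R)-4-hydroxy-3,7-dimethylocta-2,6-dienyl]-4-methoxyphenyl}acrylic acid
Conditions: LiOH·H2O (3 equiv), THF/H2O (3:1), 0 °C → rt; then cold 0.5 M HCl to pH 3–4
Reagents that add atoms: lithium hydroxide, [Li+].[OH-]
Why: Saponification by acyl substitution at the ester carbonyl, which does not disturb the Z alkene; the C4' alcohol has no acidic hydrogen and is inert to base, and brief cold acidification avoids ionising the allylic alcohol.

Step 6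
Reactants: 9 (Z)-3-{3-[(2E,4R)-4-hydroxy-3,7-dimethylocta-2,6-dienyl]-4-methoxyphenyl}acrylic acid
Product: 11 (Z)-3-{3-[(2E,4R)-4-acetoxy-3,7-dimethylocta-2,6-dienyl]-4-methoxyphenyl}acrylic acid (CNP0206859.3), via mixed acetic anhydride of the acetoxy acid 10 (not isolated)
Conditions: Ac2O (5 equiv), pyridine, DMAP (5 mol %), CH2Cl2, 0 °C → rt; then H2O, rt
Reagents that add atoms: acetic anhydride, CC(=O)OC(C)=O
Why: DMAP-catalysed acetylation of the secondary allylic alcohol with retention at C4', since the C–O bond is not broken; the carboxyl group becomes the mixed anhydride 10 in the same flask, and water hydrolyses it at the acetyl carbonyl during the quench. Because the ester was cleaved in step 5, no hydroxide meets the acetate.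

## Compound list

1 | 2-allylanisole (1-allyl-2-methoxybenzene) | COc1ccccc1CC=C | starting material
2 | methacrolein | CC(=C)C=O | starting material
3 | (E)-4-(2-methoxyphenyl)-2-methylbut-2-enal | COc1ccccc1C/C=C(\C)C=O | intermediate
4 | methyl propiolate | C#CC(=O)OC | starting material
5 | methyl (Z)-3-{4-methoxy-3-[(E)-3-methyl-4-oxobut-2-enyl]phenyl}acrylate | COC(=O)/C=C\c1ccc(OC)c(C/C=C(\C)C=O)c1 | intermediate
6 | methyl (Z)-3-{3-[(2E,4R)-4-(diisopinocampheylboryloxy)-3-methylhepta-2,6-dienyl]-4-methoxyphenyl}acrylate | COC(=O)/C=C\c1ccc(OC)c(C/C=C(\C)[C@@H](CC=C)OB([C@H]2C[C@H]3C[C@@H]([C@@H]2C)C3(C)C)[C@H]2C[C@H]3C[C@@H]([C@@H]2C)C3(C)C)c1 | intermediate (not isolated)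
7 | methyl (Z)-3-{3-[(2E,4R)-4-hydroxy-3-methylhepta-2,6-dienyl]-4-methoxyphenyl}acrylate | COC(=O)/C=C\c1ccc(OC)c(C/C=C(\C)[C@@H](CC=C)O)c1 | intermediate
8 | methyl (Z)-3-{3-[(2E,4R)-4-hydroxy-3,7-dimethylocta-2,6-dienyl]-4-methoxyphenyl}acrylate | COC(=O)/C=C\c1ccc(OC)c(C/C=C(\C)[C@@H](CC=C(C)C)O)c1 | intermediate
9 | (Z)-3-{3-[(2E,4R)-4-hydroxy-3,7-dimethylocta-2,6-dienyl]-4-methoxyphenyl}acrylic acid | COc1ccc(/C=C\C(=O)O)cc1C/C=C(\C)[C@@H](CC=C(C)C)O | intermediate
10 | acetic (Z)-3-{3-[(2E,4R)-4-acetoxy-3,7-dimethylocta-2,6-dienyl]-4-methoxyphenyl}acrylic anhydride | COc1ccc(/C=C\C(=O)OC(C)=O)cc1C/C=C(\C)[C@@H](CC=C(C)C)OC(C)=O | intermediate (not isolated)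
11 | (Z)-3-{3-[(2E,4R)-4-acetoxy-3,7-dimethylocta-2,6-dienyl]-4-methoxyphenyl}acrylic acid | COc1ccc(/C=C\C(=O)O)cc1C/C=C(\C)[C@@H](CC=C(C)C)OC(C)=O | target

## Step count and risks

Total steps: 6. Longest linear sequence: 6 steps (1 → 3 → 5 → 7 → 8 → 9 → 11).

**Step 2 (key step).**
- What may go wrong: Friedel–Crafts consumption of the aldehyde by a second arene, or acid-induced migration of the C2'=C3' double bond; attack at C6 or a second alkyne insertion at the new alkene; Z to E isomerisation on prolonged exposure to acid.
- Fallback: it sets out from 1 and rejoins the route at 5, and the enal never meets acid.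
  - Rieche formylation of 1 (Cl2CHOMe, TiCl4, CH2Cl2, −78 → 0 °C) para to the methoxy group should give 3-allyl-4-methoxybenzaldehyde F1.
  - Still–Gennari olefination of F1 (methyl bis(2,2,2-trifluoroethyl)phosphonoacetate, KN(SiMe3)2, 18-crown-6, THF, −78 °C) should give methyl (Z)-3-(3-allyl-4-methoxyphenyl)acrylate F2.
  - Cross-metathesis of F2 with 2 under the conditions of step 1 should give 5.

**Step 1.**
- What may go wrong: migration of the allyl double bond into conjugation with ring A by ruthenium hydride species, homodimerisation of 1, and slow turnover with the 1,1-disubstituted electron-poor partner.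
- Fallback: it sets out from 1 and rejoins at 3. Ozonolysis of 1 (O3, CH2Cl2, −78 °C; then PPh3) should give 2-(2-methoxyphenyl)acetaldehyde F3. Wittig olefination of F3 with the stabilised ylide 2-(triphenylphosphoranylidene)propanal (toluene, 80 °C) should give the E enal 3.

**Step 4.**
- What may go wrong: engagement of the Z-acrylate by the ruthenium alkylidene (cleavage or Z to E isomerisation), or migration of the terminal double bond before metathesis.
- Fallback: it sets out from 5, rejoins at 8 and uses no metathesis after the key step.
  - Addition of prenylbarium chloride (from prenyl chloride and activated barium made from BaI2 and lithium biphenylide, THF, −78 °C) reacts through its unsubstituted carbon and should give the racemic carbinol methyl (Z)-3-{3-[(2E)-4-hydroxy-3,7-dimethylocta-2,6-dienyl]-4-methoxyphenyl}acrylate F4.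
  - Dess–Martin oxidation of F4 should give the enone methyl (Z)-3-{3-[(2E)-3,7-dimethyl-4-oxoocta-2,6-dienyl]-4-methoxyphenyl}acrylate F5.
  - Corey–Bakshi–Shibata reduction of F5 ((S)-2-methyl-CBS-oxazaborolidine, catecholborane, toluene, −78 °C), with the alkenyl group as the large substituent, should give 8 with the R configuration.

**Step 6.**
- What may go wrong: acyl transfer from the mixed anhydride 10 to the hydroxyl group of a second molecule (oligomeric esters), and Z to E isomerisation of the activated acryloyl unit by reversible conjugate addition of pyridine or DMAP.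
- Fallback: it sets out from 9 and rejoins at 11.
  - Alkylation of the carboxylate of 9 (phenacyl bromide, KHCO3, DMF, rt) should give 2-oxo-2-phenylethyl (Z)-3-{3-[(2E,4R)-4-hydroxy-3,7-dimethylocta-2,6-dienyl]-4-methoxyphenyl}acrylate F6.
  - Acetylation of F6 (Ac2O, pyridine, DMAP) should give 2-oxo-2-phenylethyl (Z)-3-{3-[(2E,4R)-4-acetoxy-3,7-dimethylocta-2,6-dienyl]-4-methoxyphenyl}acrylate F7.
  - Reductive removal of the phenacyl group from F7 (Zn, AcOH, rt) should free the acid 11 without touching the acetate.

## Further compounds

F1 | step 2 | 3-allyl-4-methoxybenzaldehyde | COc1ccc(C=O)cc1CC=C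
F2 | step 2 | methyl (Z)-3-(3-allyl-4-methoxyphenyl)acrylate | COC(=O)/C=C\c1ccc(OC)c(CC=C)c1
F3 | step 1 | 2-(2-methoxyphenyl)acetaldehyde | COc1ccccc1CC=O
F4 | step 4 | methyl (Z)-3-{3-[(2E)-4-hydroxy-3,7-dimethylocta-2,6-dienyl]-4-methoxyphenyl}acrylate (racemic) | COC(=O)/C=C\c1ccc(OC)c(C/C=C(\C)C(O)CC=C(C)C)c1
F5 | step 4 | methyl (Z)-3-{3-[(2E)-3,7-dimethyl-4-oxoocta-2,6-dienyl]-4-methoxyphenyl}acrylate | COC(=O)/C=C\c1ccc(OC)c(C/C=C(\C)C(=O)CC=C(C)C)c1
F6 | step 6 | 2-oxo-2-phenylethyl (Z)-3-{3-[(2E,4R)-4-hydroxy-3,7-dimethylocta-2,6-dienyl]-4-methoxyphenyl}acrylate | COc1ccc(/C=C\C(=O)OCC(=O)c2ccccc2)cc1C/C=C(\C)[C@@H](CC=C(C)C)O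
F7 | step 6 | 2-oxo-2-phenylethyl (Z)-3-{3-[(2E,4R)-4-acetoxy-3,7-dimethylocta-2,6-dienyl]-4-methoxyphenyl}acrylate | COc1ccc(/C=C\C(=O)OCC(=O)c2ccccc2)cc1C/C=C(\C)[C@@H](CC=C(C)C)OC(C)=O
A1 | alternative 1 | methyl 3-[(2E,4R)-4-(tert-butyldimethylsilyloxy)-3,7-dimethylocta-2,6-dienyl]-4-methoxybenzoate | COC(=O)c1ccc(OC)c(C/C=C(\C)[C@@H](CC=C(C)C)O[Si](C)(C)C(C)(C)C)c1
A2 | alternative 1 | methyl coumalate (methyl 2-oxo-2H-pyran-5-carboxylate) | COC(=O)C1=COC(=O)C=C1
A3 | alternative 1 | (4E,6R)-6-(tert-butyldimethylsilyloxy)-1-methoxy-5,9-dimethyldeca-4,8-dien-1-yne | COC#CC/C=C(\C)[C@@H](CC=C(C)C)O[Si](C)(C)C(C)(C)C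
A4 | alternative 2 | 2-(trimethylsilyl)ethyl (Z)-3-{3-[(2E,4R)-4-acetoxy-3,7-dimethylocta-2,6-dienyl]-4-methoxyphenyl}acrylate | C[Si](C)(C)CCOC(=O)/C=C\c1ccc(OC)c(C/C=C(\C)[C@@H](CC=C(C)C)OC(C)=O)c1
A5 | alternative 2 | 1,3-dioxoisoindolin-2-yl (3R,4E)-3-acetoxy-6-{2-methoxy-5-[(Z)-3-oxo-3-(2-(trimethylsilyl)ethoxy)prop-1-enyl]phenyl}-4-methylhex-4-enoate | C[Si](C)(C)CCOC(=O)/C=C\c1ccc(OC)c(C/C=C(\C)[C@@H](CC(=O)ON2C(=O)c3ccccc3C2=O)OC(C)=O)c1
A6 | alternative 2 | 1-bromo-2-methylprop-1-ene | CC(C)=CBr
A7 | alternative 3 | methyl (Z)-3-{3-[(2E,4R)-4-hydroxy-3,7-dimethylocta-2,6-dienyl]-4-methoxyphenyl}acrylate | COC(=O)/C=C\c1ccc(OC)c(C/C=C(\C)[C@@H](CC=C(C)C)O)c1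
A8 | alternative 3 | methyl (Z)-3-{3-[(E)-3-iodobut-2-enyl]-4-methoxyphenyl}acrylate | COC(=O)/C=C\c1ccc(OC)c(C/C=C(\C)I)c1
A9 | alternative 3 | 4-methylpent-3-enal | CC(C)=CCC=O
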